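Ring B (C5–C6–C7–C8–C9–C10, eremophilane numbering) is cut at C5–C10 and C8–C9. One intramolecular Diels–Alder reaction of an acyclic triene should make both bonds, close ring A around the new C5–C10 bond and set C5, C9 and C10 from the C3/C4 stereocentres of the tether. The step exploits the vicinal C8 ketone/C9 oxygen pair of ring B, which is carried by boron on both reacting termini, and the cis C5/C10 fusion, which a Z-diene enforces. The precursor is a (7Z,9E)-dienylboronate whose terminal alkyne is hydroborated in the flask to the (E)-alkenylborane dienophile; its Z-alkene comes from a temporary lactone ring.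

Key step: step 8

Remark: eremophilane numbering (C1–C15) is used for the skeleton in all intermediates, β is the face of the C5 methyl group, and pent-4-ynal is made fresh because it is volatile.

Step 1
Reactants: 1 pent-4-yn-1-ol
Product: 2 pent-4-ynal
Conditions: TEMPO (10 mol %), PhI(OAc)2 (1.1 equiv), CH2Cl2, 23 °C; short-path distillation, used as a CH2Cl2 solution
Reagents that add atoms: none
Why: The oxoammonium (TEMPO) oxidation of a primary alcohol stops at the aldehyde and leaves the terminal alkyne untouched.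

Step 2
Reactants: 2 pent-4-ynal; 3 (S)-4-benzyl-3-propionyloxazolidin-2-one
Product: 4 (S)-4-benzyl-3-[(2S,3R)-3-hydroxy-2-methylhept-6-ynoyl]oxazolidin-2-one
Conditions: 3, Bu2BOTf (1.1 equiv), iPr2NEt (1.2 equiv), CH2Cl2, 0 °C; then 2, −78 → 0 °C; pH 7 buffer, MeOH, H2O2
Reagents that add atoms: none
Why: Evans syn-aldol reaction: the (Z)-boron enolate reacts through a Zimmerman–Traxler chair on the face away from the benzyl group, which sets the carbinol carbon (later C3, R) and the methyl-bearing carbon (later C4) in the syn relation.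

Step 3
Reactants: 4 (S)-4-benzyl-3-[(2S,3R)-3-hydroxy-2-methylhept-6-ynoyl]oxazolidin-2-one
Product: 5 (2S,3R)-3-hydroxy-N-methoxy-N,2-dimethylhept-6-ynamide
Conditions: MeONHMe·HCl (3 equiv), AlMe3 (3 equiv), CH2Cl2, −15 → 23 °C; aq potassium sodium tartrate
Reagents that add atoms: N,O-dimethylhydroxylamine hydrochloride, CNOC.Cl
Why: Weinreb transamidation: the aluminium amide, anchored by the β-alkoxide, attacks only the exocyclic imide carbonyl, so the auxiliary is released without retro-aldol cleavage or epimerisation.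

Step 4
Reactants: 5 (2S,3R)-3-hydroxy-N-methoxy-N,2-dimethylhept-6-ynamide
Product: 6 (3S,4R)-4-hydroxy-3-methyloct-7-yn-2-one
Conditions: MeMgBr (3.5 equiv), THF, −20 → 0 °C; aq NH4Cl
Reagents that add atoms: methylmagnesium bromide, C[Mg]Br
Why: Weinreb ketone synthesis: the chelated tetrahedral intermediate prevents a second addition, and the alkoxide and any acetylide formed by the excess Grignard reagent are simply reprotonated on work-up; the new methyl becomes C14.

Step 5
Reactants: 6 (3S,4R)-4-hydroxy-3-methyloct-7-yn-2-one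
Product: 8 (5R,6R)-6-(but-3-yn-1-yl)-4,5-dimethyl-5,6-dihydro-2H-pyran-2-one, via phosphorane ester 7 (not isolated)
Conditions: Ph3P=C=C=O (1.2 equiv), toluene, 100 °C
Reagents that add atoms: (triphenylphosphoranylidene)ketene, O=C=C=P(c1ccccc1)(c1ccccc1)c1ccccc1
Why: The hydroxyl adds to the ketene carbon to give a stabilised ester ylide that closes by intramolecular Wittig olefination onto the methyl ketone; the six-membered ring forces the new trisubstituted C5=C6 alkene to carry C4 and C7 on the same side (the Z geometry needed later) and masks the C3 oxygen.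

Step 6
Reactants: 8 (5R,6R)-6-(but-3-yn-1-yl)-4,5-dimethyl-5,6-dihydro-2H-pyran-2-one
Product: 9 (5R,6R)-6-(but-3-yn-1-yl)-4,5-dimethyl-5,6-dihydro-2H-pyran-2-ol
Conditions: iBu2AlH (1.1 equiv), CH2Cl2, −78 °C; aq potassium sodium tartrate
Reagents that add atoms: none
Why: 1,2-Reduction of the unsaturated lactone stops at the lactol because the tetrahedral aluminate is stable at −78 °C; the anomeric centre is of no consequence.

Step 7
Reactants: 9 (5R,6R)-6-(but-3-yn-1-yl)-4,5-dimethyl-5,6-dihydro-2H-pyran-2-ol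
Product: 10 (5R,6R,7Z,9E)-6,7-dimethyl-10-(4,4,5,5-tetramethyl-1,3,2-dioxaborolan-2-yl)deca-7,9-dien-1-yn-5-ol
Conditions: CH2(Bpin)2 (3.0 equiv), lithium 2,2,6,6-tetramethylpiperidide (3.0 equiv), THF, 0 °C; then 9, −78 → 23 °C; aq NH4Cl
Reagents that add atoms: bis(pinacolato)borylmethane, CC1(C)OB(CB2OC(C)(C)C(C)(C)O2)OC1(C)C
Why: Boron–Wittig olefination: the lithiated geminal bis(boronate) adds to the (Z)-enal form of the opened lactol and syn B–O elimination gives the (E)-alkenylboronate (boron on C8, trans to C6), while the Z alkene from the lactone is retained; the excess base covers the O–H and alkyne C–H protons.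

Step 8
Reactants: 10 (5R,6R,7Z,9E)-6,7-dimethyl-10-(4,4,5,5-tetramethyl-1,3,2-dioxaborolan-2-yl)deca-7,9-dien-1-yn-5-ol
Product: 13 (1R,2S,4aR,5R,6R,8aS)-4a,5-dimethyl-1,2,4a,5,6,7,8,8a-octahydronaphthalene-1,2,6-triol, via alkenyl-dicyclohexylborane 11 (not isolated), via bis-boryl cycloadduct 12 (not isolated)
Conditions: Cy2BH (2.1 equiv, from BH3·SMe2 and cyclohexene), THF, 0 → 23 °C; then toluene (0.02 M), 85 °C; then NaOH, H2O2, 0 → 23 °C
Reagents that add atoms: hydrogen peroxide, OO
Why: Syn hydroboration of the terminal alkyne (the hydroxyl is bound as a borinate) gives the (E)-alkenyl-dicyclohexylborane 11, whose empty boron p orbital lowers the LUMO of the C9=C10 dienophile so that it adds in a concerted, suprafacial [4+2] cycloaddition across C5 and C8 of the tethered 1-boryl diene, after which both C–B bonds are oxidised with retention. The closest known reaction types are the Diels–Alder reaction of B-alkenyl dialkylboranes (vinylborane dienophiles) and the intramolecular Diels–Alder reaction of 1-boryl-1,3-dienes. Ring A closes through the new C5–C10 bond as a chair-like six-membered ring over the four-carbon tether C4–C3–C2–C1 (the 1,3,9-decatriene mode), and ring B is the cyclohexene formed by the cycloaddition itself through a boat-like array. Because the tether stands on the inside (Z) position of C5=C6, only the tether-exo geometry can reach C10, so the ring fusion must be cis (C5 methyl and C10 hydrogen on one face), and the E alkene places boron trans to C1 and endo, which fixes C9 (oxygen β, cis to the C10 hydrogen); C8 is set by the E boryl group but later becomes the ketone. The face of the diene is chosen by the C4 stereocentre: A(1,3) strain with C7 holds the C4–H bond in the diene plane, the tether (C3) reaches the dienophile from one face and the C4 methyl occupies the other, so the C4 and C5 methyl groups end up cis and the tether chair carries the C3 oxygen and the C4 methyl equatorially. The step needs hydroboration of the alkyne in preference to the dienylboronate (secured by the bulk of Cy2BH and the low reactivity of the boryl diene) and intramolecular in preference to intermolecular cycloaddition (secured by high dilution).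

Step 9
Reactants: 13 (1R,2S,4aR,5R,6R,8aS)-4a,5-dimethyl-1,2,4a,5,6,7,8,8a-octahydronaphthalene-1,2,6-triol
Product: 14 (1R,4aR,5R,6R,8aS)-1,6-dihydroxy-4a,5-dimethyl-4a,5,6,7,8,8a-hexahydronaphthalen-2(1H)-one
Conditions: MnO2 (activated, 15 equiv), CH2Cl2, 23 °C
Reagents that add atoms: none
Why: MnO2 oxidises allylic alcohols much faster than saturated ones, so only the C8 carbinol next to C6=C7 should be converted (chemoselective allylic oxidation), which also erases the inconsequential C8 stereocentre.

Step 10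
Reactants: 14 (1R,4aR,5R,6R,8aS)-1,6-dihydroxy-4a,5-dimethyl-4a,5,6,7,8,8a-hexahydronaphthalen-2(1H)-one
Product: 15 (1R,4aR,5R,6R,8aS)-1,6-dihydroxy-3-iodo-4a,5-dimethyl-4a,5,6,7,8,8a-hexahydronaphthalen-2(1H)-one
Conditions: I2 (2 equiv), pyridine/CH2Cl2 1:1, 23 °C
Reagents that add atoms: iodine, II
Why: α-Iodination of the enone by the pyridine-mediated addition–iodination–elimination sequence (Baylis–Hillman type) places iodine on C7, the only vinylic α-carbon, and tolerates the quaternary neighbour of C6 and free hydroxyl groups.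

Step 11
Reactants: 15 (1R,4aR,5R,6R,8aS)-1,6-dihydroxy-3-iodo-4a,5-dimethyl-4a,5,6,7,8,8a-hexahydronaphthalen-2(1H)-one
Product: 16 (1R,4aR,5R,6R,8aS)-1,6-dihydroxy-4a,5-dimethyl-3-(prop-1-en-2-yl)-4a,5,6,7,8,8a-hexahydronaphthalen-2(1H)-one
Conditions: isopropenyl-Bpin (1.5 equiv), Pd(dppf)Cl2 (5 mol %), K3PO4, dioxane/H2O, 50 °C
Reagents that add atoms: 2-isopropenyl-4,4,5,5-tetramethyl-1,3,2-dioxaborolane, C=C(C)B1OC(C)(C)C(C)(C)O1
Why: Suzuki–Miyaura coupling of the 2-iodoenone (fast oxidative addition to zerovalent palladium) installs C11–C13 on C7 without touching a stereocentre.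

Step 12
Reactants: 16 (1R,4aR,5R,6R,8aS)-1,6-dihydroxy-4a,5-dimethyl-3-(prop-1-en-2-yl)-4a,5,6,7,8,8a-hexahydronaphthalen-2(1H)-one
Product: 17 (1R,4aR,5R,6R,8aS)-4a,5-dimethyl-2-oxo-3-(prop-1-en-2-yl)-1,2,4a,5,6,7,8,8a-octahydronaphthalene-1,6-diyl bis[(2Z)-2-methylbut-2-enoate]
Conditions: angelic acid, 2,4,6-trichlorobenzoyl chloride, Et3N, toluene, 23 °C; then 16, 80 °C (no DMAP)
Reagents that add atoms: angelic acid, C/C=C(/C)C(=O)O
Why: Yamaguchi esterification through the mixed anhydride acylates both secondary alcohols, and leaving out a nucleophilic catalyst avoids isomerisation of the (Z)-angelate to the (E)-tiglate; C7 is still sp2 here, so the base cannot epimerise it.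

Step 13
Reactants: 17 (1R,4aR,5R,6R,8aS)-4a,5-dimethyl-2-oxo-3-(prop-1-en-2-yl)-1,2,4a,5,6,7,8,8a-octahydronaphthalene-1,6-diyl bis[(2Z)-2-methylbut-2-enoate]
Product: 18 (1R,3R,4aR,5R,6R,8aS)-4a,5-dimethyl-2-oxo-3-(prop-1-en-2-yl)decahydronaphthalene-1,6-diyl bis[(2Z)-2-methylbut-2-enoate]
Conditions: [(Ph3P)CuH]6 (0.4 equiv), H2O (3 equiv), toluene, 23 °C
Reagents that add atoms: none
Why: Copper hydride conjugate reduction: hydride should add to C6 of the ketone-activated enone much faster than to the α,β-disubstituted angelate esters, and kinetic protonation of the cross-conjugated copper dienolate at C7 (α-carbon, axial approach) should give the equatorial 7β-isopropenyl group, which is also the thermodynamically favoured epimer of the cis-decalin, without moving the double bond into conjugation.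

Compound list
1 | pent-4-yn-1-ol | C#CCCCO | starting material
2 | pent-4-ynal | C#CCCC=O | intermediate
3 | (S)-4-benzyl-3-propionyloxazolidin-2-one | CCC(=O)N1[C@@H](Cc2ccccc2)COC1=O | starting material
4 | (S)-4-benzyl-3-[(2S,3R)-3-hydroxy-2-methylhept-6-ynoyl]oxazolidin-2-one | C#CCC[C@@H](O)[C@H](C)C(=O)N1[C@@H](Cc2ccccc2)COC1=O | intermediate
5 | (2S,3R)-3-hydroxy-N-methoxy-N,2-dimethylhept-6-ynamide | C#CCC[C@@H](O)[C@H](C)C(=O)N(C)OC | intermediate
6 | (3S,4R)-4-hydroxy-3-methyloct-7-yn-2-one | C#CCC[C@@H](O)[C@H](C)C(C)=O | intermediate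
7 | (3S,4R)-3-methyl-2-oxooct-7-yn-4-yl (triphenylphosphoranylidene)acetate | C#CCC[C@@H](OC(=O)C=P(c1ccccc1)(c1ccccc1)c1ccccc1)[C@H](C)C(C)=O | intermediate (not isolated)
8 | (5R,6R)-6-(but-3-yn-1-yl)-4,5-dimethyl-5,6-dihydro-2H-pyran-2-one (5,6-cis) | C#CCC[C@H]1OC(=O)C=C(C)[C@H]1C | intermediate
9 | (5R,6R)-6-(but-3-yn-1-yl)-4,5-dimethyl-5,6-dihydro-2H-pyran-2-ol (both anomers) | C#CCC[C@H]1OC(O)C=C(C)[C@H]1C | intermediate
10 | (5R,6R,7Z,9E)-6,7-dimethyl-10-(4,4,5,5-tetramethyl-1,3,2-dioxaborolan-2-yl)deca-7,9-dien-1-yn-5-ol | C#CCC[C@@H](O)[C@H](C)/C(C)=C\C=C\B1OC(C)(C)C(C)(C)O1 | intermediate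
11 | (1E,7Z,9E)-1-(dicyclohexylboryl)-5-O-(dicyclohexylboryl) derivative of 10, i.e. the (E)-alkenylborane formed at the former alkyne | C1CCCCC1B(C1CCCCC1)/C=C/CC[C@@H](OB(C1CCCCC1)C1CCCCC1)[C@H](C)/C(C)=C\C=C\B1OC(C)(C)C(C)(C)O1 | intermediate (not isolated)
12 | cis-fused cycloadduct: 4β,5β-dimethyl-10βH-octal-6-ene carrying 3α-OBCy2, 8β-Bpin and 9β-BCy2 | CC1(C)OB(OC1(C)C)[C@H]1C=C[C@]2(C)[C@@H](C)[C@H](OB(C3CCCCC3)C3CCCCC3)CC[C@@H]2[C@H]1B(C1CCCCC1)C1CCCCC1 | intermediate (not isolated)
13 | (1R,2S,4aR,5R,6R,8aS)-4a,5-dimethyl-1,2,4a,5,6,7,8,8a-octahydronaphthalene-1,2,6-triol (3α,8β,9β-triol, Δ6) | O[C@H]1C=C[C@]2(C)[C@@H](C)[C@H](O)CC[C@@H]2[C@H]1O | intermediate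
14 | (1R,4aR,5R,6R,8aS)-1,6-dihydroxy-4a,5-dimethyl-4a,5,6,7,8,8a-hexahydronaphthalen-2(1H)-one | O=C1C=C[C@]2(C)[C@@H](C)[C@H](O)CC[C@@H]2[C@H]1O | intermediate
15 | (1R,4aR,5R,6R,8aS)-1,6-dihydroxy-3-iodo-4a,5-dimethyl-4a,5,6,7,8,8a-hexahydronaphthalen-2(1H)-one | O=C1C(I)=C[C@]2(C)[C@@H](C)[C@H](O)CC[C@@H]2[C@H]1O | intermediate
16 | (1R,4aR,5R,6R,8aS)-1,6-dihydroxy-4a,5-dimethyl-3-(prop-1-en-2-yl)-4a,5,6,7,8,8a-hexahydronaphthalen-2(1H)-one | O=C1C(C(C)=C)=C[C@]2(C)[C@@H](C)[C@H](O)CC[C@@H]2[C@H]1O | intermediate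
17 | (1R,4aR,5R,6R,8aS)-4a,5-dimethyl-2-oxo-3-(prop-1-en-2-yl)-1,2,4a,5,6,7,8,8a-octahydronaphthalene-1,6-diyl bis[(2Z)-2-methylbut-2-enoate] | O=C1C(C(C)=C)=C[C@]2(C)[C@@H](C)[C@H](OC(=O)/C(C)=C\C)CC[C@@H]2[C@H]1OC(=O)/C(C)=C\C | intermediate
18 | (1R,3R,4aR,5R,6R,8aS)-4a,5-dimethyl-2-oxo-3-(prop-1-en-2-yl)decahydronaphthalene-1,6-diyl bis[(2Z)-2-methylbut-2-enoate] (3α,9β-bis(angeloyloxy)-10βH-eremophil-11-en-8-one) | C=C(C)[C@H]1C[C@@]2(C)[C@H](CC[C@@H](OC(=O)/C(C)=C\C)[C@@H]2C)[C@@H](OC(=O)/C(C)=C\C)C1=O | target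

Total step count: 13
Longest linear sequence: 13 steps (1 → 18; compound 3 enters at step 2)

Steps most likely to fail

Step 8. The twisted s-cis conformer of the Z-diene may form too slowly. The alkenyl(dialkyl)borane could then be consumed by a second hydroboration, by boron exchange with the boronate or by intermolecular cycloaddition before the ring closes. The fallback sets out from 10 and replaces the in-flask borane by an isolable boronic ester dienophile and a purely thermal cycloaddition. Hydroboration of the alkyne with pinacolborane (Cp2ZrHCl 10 mol %, Et3N 10 mol %, 50 °C; aqueous work-up) should give (1E,5R,6R,7Z,9E)-6,7-dimethyl-1,10-bis(4,4,5,5-tetramethyl-1,3,2-dioxaborolan-2-yl)deca-1,7,9-trien-5-ol F1, which has no B–H bond left. Heating F1 in toluene (160 °C, BHT, sealed tube) should give, through the same tether-exo and boron-endo geometry, the 3α-hydroxy-8β,9β-bis(pinacolboryl) cis-octalin cycloadduct F2. Oxidation of F2 with NaBO3·4H2O (THF/H2O) returns to the route at 13.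

Step 13. Hydride may also be delivered to the angelate esters or to the carbonyl carbon, or the copper dienolate may be protonated at its terminal carbon so that the double bond moves into conjugation. The fallback sets out from 16 and reverses the order of the last two operations, so that no enoate is present during the reduction. Treatment of 16 with [(Ph3P)CuH]6 in wet toluene should give 3α,9β-dihydroxy-10βH-eremophil-11-en-8-one F4. Esterification of both hydroxyl groups of F4 with the angelic mixed anhydride under the conditions of step 12 then gives 18. Since C7 of F4 already carries its substituent equatorially, the thermodynamic arrangement, the brief exposure to Et3N should not epimerise it.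

Step 7. The lactol may open only slowly, so that the strongly basic carbanion deprotonates the γ-position of the (Z)-enal, with loss of the Z geometry and of the C4 configuration. The fallback sets out from 9 and uses a non-basic chromium carbenoid followed by a palladium borylation. Takai olefination (CrCl2, CHI3, THF/dioxane, 0 °C) should give (5R,6R,7Z,9E)-10-iodo-6,7-dimethyldeca-7,9-dien-1-yn-5-ol F3. Miyaura borylation of F3 (B2pin2, PdCl2(PPh3)2, PPh3, KOPh, toluene, 50 °C) returns to the route at 10.

Further compounds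
F1 | step 8 | (1E,5R,6R,7Z,9E)-6,7-dimethyl-1,10-bis(4,4,5,5-tetramethyl-1,3,2-dioxaborolan-2-yl)deca-1,7,9-trien-5-ol | CC1(C)OB(/C=C/CC[C@@H](O)[C@H](C)/C(C)=C\C=C\B2OC(C)(C)C(C)(C)O2)OC1(C)C
F2 | step 8 | 3α-hydroxy-8β,9β-bis(pinacolboryl) cis-octalin cycloadduct (4β,5β-dimethyl, 10βH, Δ6) | CC1(C)OB(OC1(C)C)[C@H]1C=C[C@]2(C)[C@@H](C)[C@H](O)CC[C@@H]2[C@H]1B1OC(C)(C)C(C)(C)O1
F3 | step 7 | (5R,6R,7Z,9E)-10-iodo-6,7-dimethyldeca-7,9-dien-1-yn-5-ol | C#CCC[C@@H](O)[C@H](C)/C(C)=C\C=C\I
F4 | step 13 | 3α,9β-dihydroxy-10βH-eremophil-11-en-8-one | C=C(C)[C@H]1C[C@@]2(C)[C@H](CC[C@@H](O)[C@@H]2C)[C@@H](O)C1=O
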